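(The data were generated by integration from invented constants.)

The constant I need is the selectivity factor κ: the first-order constant for target going on to over-reaction product, divided by that for starting material being used up. I want the share of target in the flasks asked about, and κ with the fraction of starting material left gives it without a clock.

in all of them: free enzyme 10 µM
- Tuesday's: starting material 0.050 M; temperature 22 °C; run made earlier
- Saturday's: starting material 0.075 M; temperature 39 °C; run made earlier
- north-west: starting material 0.10 M; temperature 30 °C; time 6.0 h
- west: starting material 0.10 M; temperature 45 °C; time 6.0 h
- south-west: starting material 0.10 M; temperature 15 °C; time 6.0 h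
- south: starting material 0.10 M; at 45 °C until 4.0 h, from then on at 15 °C; time 6.0 h

- Tuesday's (time / h: target / %, over-reaction product / %): 0.250: 4, 0; 0.500: 5, 0; 1.00: 11, 0; 2.00: 21, 4; 4.00: 24, 17
- Saturday's (time / h: target / %, over-reaction product / %): 0.417: 14, 5; 0.833: 18, 12; 1.33: 15, 30; 2.00: 14, 46; 2.50: 11, 54

(scatter of a reading: 1.5 percentage points)



1. the flask that comes out highest in share of target in all that became target or over-reaction product, or "all alike" when all lie within 1.5 percentage points (north-west / west / south-west / south / all alike)
2. share of target in all that became target or over-reaction product, north-west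
3. share of target in all that became target or over-reaction product, west
4. share of target in all that became target or over-reaction product, south-west
5. share of target in all that became target or over-reaction product, south

1. Main step alone: starting material → target at constant free enzyme. What converts is target, so the share stands at 100 per cent.

2. Now add target → over-reaction product. Dividing the rate of over-reaction by the rate of conversion removes time: dc(over-reaction product)/dc(converted) = κ·c(target)/c(starting material). Tuesday's readings from 2.00 h to 4.00 h give κ, the constant of target's loss over that of starting material's loss, as 2.42. Saturday's from 0.833 h to 2.00 h give 3.90. Both are readings and carry the scatter. Integrated, with a the fraction of starting material left, the share is s = (a − a^κ)/((κ − 1)(1 − a)).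

3. Now add temperature. I draw ln κ as a straight line in temperature through the two runs, with slope 0.0280 K⁻¹. So my line puts κ at 1.99 at 15 °C, 3.03 at 30 °C and 4.61 at 45 °C, higher at the hot end than at the cold end.

4. Last comes a. I take conversion as first order, ignoring the different charges. The last readings give 0.132 h⁻¹ on Tuesday's run and 0.420 h⁻¹ on Saturday's, and a second straight line of the same kind through these two has slope 0.0681 K⁻¹. By my reckoning south-west then keeps a = 61.2%, north-west 25.5%, west 2.26%.

5. My shares are 61.3% for south-west, 15.9% for north-west and 0.639% for west. For south I reckon a = 7.98% and a share of 2.40% at its change at 4.0 h, and I expect the share to stay near that. So I pick south-west.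

The forecast also picks south-west, with 17%, 0.5%, 68% and 2.5% for north-west, west, south-west and south, its south-west figure above mine, and it warns: “Saturation or enzyme death at 0.10 M or 45 °C cannot be excluded”.

The flask gives south-west as highest, at 79.5%, with 22.8% for north-west, 0.377% for west and 2.37% for south. South-west still holds 77% of its starting material unbound at 6.00 h, more than my a. Put that a into the rule with the same κ and south-west's share comes to 76.6%.

    target → over-reaction product (k = 1.50 × 10⁻⁴ s⁻¹, Ea = 96.0 kJ mol⁻¹)
    starting material + free enzyme ⇌ complex (K = 30.0 M⁻¹, k = 46.0 M⁻¹ s⁻¹, Ea = 42.0 kJ mol⁻¹, ΔH = 6.00 kJ mol⁻¹)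
    complex ⇌ free enzyme + target (K = 0.0320 M, k = 0.840 s⁻¹, Ea = 71.0 kJ mol⁻¹, ΔH = −12.0 kJ mol⁻¹)
    free enzyme → unfolded enzyme (k = 9.70 × 10⁻⁷ s⁻¹, Ea = 181 kJ mol⁻¹)
    (constants at 30 °C)

For the west charge run at 20 °C my line for κ gives 2.29, and with 66% of its starting material left the rule gives 62.4%. That flask computes to 63.5%.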